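**Plan**
1. Retrosynthetic cuts: first the C5–alkenyl bond (side chain). Then, together, O1–C7a and C3–C3a, the two bonds that tie the O1–C2–C3 unit to the benzene ring. The three-atom unit goes back to an erythro 2,3-epoxy alcohol, made from 3,4-dimethoxybenzaldehyde and a vinyl anion.
2. Enabling feature: in the benzene ring C3a–C4–C5–C6–C7–C7a, C7a is flanked by C7(OMe) and C3a by unsubstituted C4. The ring can therefore be entered as 4,4-dimethoxycyclohexa-2,5-dienone (C7 = ketal carbon, C4 = C=O). There C7a and C3a are the β- and α-carbons of an enone, a 1,2-ambiphile that takes O at C7a and then C at C3a, the orientation a 3-methoxyaryne would reverse.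
3. Forward order: epoxy alcohol (2 steps); annulation closes the dihydrofuran ring on the dienone; the surviving enone is iodinated at C5; reduction and acid remove the helpers (C4=O, one C7–OMe) and restore the benzene ring; a Stille coupling joins the (E)-hydroxypropenyl chain.
4. Stereochemistry: both centres come from one Sharpless kinetic-resolution epoxidation. C2 is carried over with retention and C3 by SN2 inversion of the oxirane carbon, which gives the trans product. The transient C3a/C7a centres are erased on aromatisation.

Key step: step 3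

Remark: the benzofuran numbering of the target (O1, C2, C3, C3a, C4–C7, C7a) is used for all intermediates; 4,4-dimethoxycyclohexa-2,5-dienone and (E)-3-(tributylstannyl)prop-2-en-1-ol are taken as catalogue compounds.

Step 1
Reactants: 1 3,4-dimethoxybenzaldehyde; 2 vinylmagnesium bromide
Product: 3 rac-1-(3,4-dimethoxyphenyl)prop-2-en-1-ol
Conditions: THF, 0 °C; then aq. NH4Cl
Reagents that add atoms: none
Why: 1,2-addition of a vinyl Grignard reagent to an aromatic aldehyde should give the racemic allylic alcohol, and no stereocontrol is needed because the next step selects one enantiomer.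

Step 2
Reactants: 3 rac-1-(3,4-dimethoxyphenyl)prop-2-en-1-ol
Product: 4 (R)-(3,4-dimethoxyphenyl)[(2S)-oxiran-2-yl]methanol (erythro)
Conditions: Ti(OiPr)4 (10 mol %), D-(−)-DIPT (12 mol %), t-BuOOH (0.45 equiv), 4 Å MS, CH2Cl2, −20 °C
Reagents that add atoms: tert-butyl hydroperoxide, CC(C)(C)OO
Why: in the Sharpless kinetic-resolution epoxidation with D-(−)-DIPT the (S)-alcohol should be epoxidised far faster than the (R)-alcohol and on the face that gives the erythro epoxy alcohol, so the titanium tartrate sets both the carbinol centre (future C2) and the oxirane centre (future C3, inverted later), and less than half an equivalent of oxidant keeps the enantiopurity of 4 high.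

Step 3
Reactants: 4 (R)-(3,4-dimethoxyphenyl)[(2S)-oxiran-2-yl]methanol; 5 4,4-dimethoxycyclohexa-2,5-dien-1-one
Product: 7 (2S,3R,3aS,7aR)-2-(3,4-dimethoxyphenyl)-3-(hydroxymethyl)-7,7-dimethoxy-3,3a,7,7a-tetrahydro-1-benzofuran-4(2H)-one, via potassium enolate 6 (not isolated)
Conditions: KHMDS (1.0 equiv), THF, −78 °C; then 5 (2 equiv), ca. 0.5 M, −78 → 0 °C; aq. NH4Cl
Reagents that add atoms: none
Why: Proposed new method: the potassium alkoxide of 4 should add reversibly to a β-carbon of dienone 5 (future C7a, O1–C7a bond), and the α-carbon of the resulting enolate 6 (future C3a) should then attack the adjacent oxirane carbon (C3–C3a bond) in an irreversible, strain-releasing step that drains the unfavourable oxa-Michael equilibrium and frees the CH2O− group. The closest known reaction types are the Weitz–Scheffer nucleophilic epoxidation of quinone monoketals (oxygen Michael addition next to the ketal carbon, then enolate ring closure) and the exo-selective Parham-type cyclisation of o-lithioaryl glycidyl ethers to 2,3-dihydrobenzofuran-3-ylmethanols; new here is an alkoxide as Michael donor combined with an epoxide as the internal electrophile. The tetrahydrofuran ring closes in the 5-(enolexo)-exo-tet mode, which allows collinear backside attack at the internal oxirane carbon, whereas the 6-endo path to the terminal carbon does not. C2 keeps the configuration of the carbinol carbon of 4 because its C–O bond is never broken, C3 results from SN2 inversion of the (S)-oxirane carbon (aryl and CH2OH trans), and C3a/C7a arise cis-fused because the short tether delivers C3 to the ring face that already bears O1 (drawn with C4 anti to CH2OH; both centres vanish in step 5, so this facial choice has no consequence). Regiochemistry needs no control, since the two enone halves of 5 are equivalent and the C4 carbonyl alone dictates oxygen at C7a, next to the ketal carbon that becomes C7–OMe, and carbon at C3a. The selectivity that is needed is addition and closure ahead of epoxide migration (Payne rearrangement) and ahead of a second annulation on the remaining enone, which cold aprotic generation of the alkoxide, high concentration and excess 5 are meant to secure.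

Step 4
Reactants: 7 the bicyclic enone from step 3
Product: 8 (2S,3R,3aS,7aR)-2-(3,4-dimethoxyphenyl)-3-(hydroxymethyl)-5-iodo-7,7-dimethoxy-3,3a,7,7a-tetrahydro-1-benzofuran-4(2H)-one
Conditions: I2, pyridine/CH2Cl2, 0 °C → rt
Reagents that add atoms: iodine, II
Why: Baylis–Hillman-type α-iodination of a cyclic enone (pyridine adds at C6, the enolate is iodinated at C5, pyridine leaves) should mark the only enone α-CH, the future C5, while iodine/pyridine is too weak an electrophile for the dimethoxyphenyl ring and leaves alcohol, ketal and stereocentres alone.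

Step 5
Reactants: 8 the α-iodoenone from step 4
Product: 10 [(2S,3R)-2-(3,4-dimethoxyphenyl)-5-iodo-7-methoxy-2,3-dihydro-1-benzofuran-3-yl]methanol, via iodo allylic alcohol 9 (not isolated)
Conditions: NaBH4, CeCl3·7H2O, MeOH, −40 °C; extractive work-up; then CSA (cat.), 4 Å MS, CH2Cl2, 0 °C → rt
Reagents that add atoms: none
Why: Luche 1,2-reduction turns the helper carbonyl into an allylic alcohol, and catalytic acid should then ionise the allylic ketal and the carbinol in turn, so that methanol (C7–OMe/C7a–H) and water (C4–OH/C3a–H) are lost in a dehydrative aromatisation that leaves C2 and C3 untouched, erases C3a and C7a, and under anhydrous conditions keeps the second C7 methoxy group.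

Step 6
Reactants: 10 the aryl iodide from step 5; 11 (E)-3-(tributylstannyl)prop-2-en-1-ol
Product: 12 hierochin B, (E)-3-[(2S,3R)-2-(3,4-dimethoxyphenyl)-3-(hydroxymethyl)-7-methoxy-2,3-dihydro-1-benzofuran-5-yl]prop-2-en-1-ol
Conditions: Pd2(dba)3 (cat.), AsPh3 (cat.), NMP, 40 °C
Reagents that add atoms: none
Why: Stille coupling of an aryl iodide with an (E)-alkenylstannane proceeds with retention of alkene geometry under neutral conditions that tolerate both free alcohols and the benzylic ether stereocentres.

**Compound list**
1 | 3,4-dimethoxybenzaldehyde | COc1ccc(C=O)cc1OC | starting material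
2 | vinylmagnesium bromide | C=C[Mg]Br | starting material
3 | rac-1-(3,4-dimethoxyphenyl)prop-2-en-1-ol | COc1ccc(C(O)C=C)cc1OC | intermediate
4 | (R)-(3,4-dimethoxyphenyl)[(2S)-oxiran-2-yl]methanol | COc1ccc([C@@H](O)[C@@H]2CO2)cc1OC | intermediate
5 | 4,4-dimethoxycyclohexa-2,5-dien-1-one | COC1(OC)C=CC(=O)C=C1 | starting material
6 | potassium (3R)-3-{(R)-(3,4-dimethoxyphenyl)[(2S)-oxiran-2-yl]methoxy}-4,4-dimethoxycyclohexa-1,5-dien-1-olate | COc1ccc([C@@H](O[C@@H]2C=C([O-])C=CC2(OC)OC)[C@@H]3CO3)cc1OC.[K+] | intermediate
7 | (2S,3R,3aS,7aR)-2-(3,4-dimethoxyphenyl)-3-(hydroxymethyl)-7,7-dimethoxy-3,3a,7,7a-tetrahydro-1-benzofuran-4(2H)-one | COc1ccc([C@H]2O[C@H]3C(OC)(OC)C=CC(=O)[C@H]3[C@@H]2CO)cc1OC | intermediate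
8 | (2S,3R,3aS,7aR)-2-(3,4-dimethoxyphenyl)-3-(hydroxymethyl)-5-iodo-7,7-dimethoxy-3,3a,7,7a-tetrahydro-1-benzofuran-4(2H)-one | COc1ccc([C@H]2O[C@H]3C(OC)(OC)C=C(I)C(=O)[C@H]3[C@@H]2CO)cc1OC | intermediate
9 | C4 carbinol from 1,2-reduction of 8: 2-(3,4-dimethoxyphenyl)-3-(hydroxymethyl)-5-iodo-7,7-dimethoxy-2,3,3a,4,7,7a-hexahydro-1-benzofuran-4-ol (C2, C3, C3a, C7a arranged as in 8; C4 epimers, not controlled and erased in the same step) | COc1ccc([C@H]2O[C@H]3C(OC)(OC)C=C(I)C(O)[C@H]3[C@@H]2CO)cc1OC | intermediate
10 | [(2S,3R)-2-(3,4-dimethoxyphenyl)-5-iodo-7-methoxy-2,3-dihydro-1-benzofuran-3-yl]methanol | COc1ccc([C@H]2Oc3c(OC)cc(I)cc3[C@@H]2CO)cc1OC | intermediate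
11 | (E)-3-(tributylstannyl)prop-2-en-1-ol | CCCC[Sn](CCCC)(CCCC)/C=C/CO | starting material
12 | hierochin B | COc1ccc([C@H]2Oc3c(OC)cc(/C=C/CO)cc3[C@@H]2CO)cc1OC | target

**Step count**
Total steps: 6. Longest linear sequence: 6 (1 → 3 → 4 → 7 → 8 → 10 → 12).

**Steps most likely to fail**

Step 3. The following processes could defeat it:
- epoxide migration in the alkoxide before conjugate addition;
- reversal of the oxa-Michael addition without ring closure;
- hydride transfer from the benzylic alkoxide to the dienone;
- a second annulation on the remaining enone.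

The fallback uses known chemistry, forms the two bonds in separate steps, sets out from 4 and comes back at 12. The sodium alkoxide of 4 (NaH, DMF, 0 °C) displaces fluoride from 3-bromo-4-fluoro-5-methoxybenzaldehyde. This is an SNAr reaction activated by the para formyl group, and the C2–O bond is untouched. It gives the aryl ether aldehyde F1. Wittig olefination with methyl (triphenylphosphoranylidene)acetate gives the (E)-cinnamate F2, and DIBAL-H at −78 °C gives the bromo allylic alcohol F3. n-BuLi (2.2 equiv, THF, −78 °C → rt) then deprotonates the alcohol and exchanges bromine for lithium. The aryllithium opens the oxirane 5-exo with inversion (Parham-type cyclisation) to give 12 with the same stereochemical logic.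

Step 5. The following processes could defeat it:
- hydrolysis of the ketal before elimination, with loss of the methyl ether;
- ionisation of the C7a–O1 bond, with opening of the furan ring;
- loss of iodine during the reduction.

The fallback removes the helper oxygen after aromatisation instead of before it. It sets out from 8 and comes back at 12. Acid alone (CSA, CH2Cl2) aromatises 8 by loss of methanol and enolisation, the normal fate of quinone-monoketal Michael adducts, to give the iodophenol F4. PhNTf2/K2CO3 sulfonylates only the phenol to give the iodo triflate F5. An iodide-selective Stille coupling with 11 (no chloride additive) gives the alkenyl triflate F6. Pd(OAc)2/dppf with HCO2H/Et3N then replaces the triflate by hydrogen to give 12.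

Step 2. Two processes could defeat it: an insufficient rate difference between the enantiomers, which would erode the enantiopurity of the epoxy alcohol, and Lewis acid induced opening of the electron-rich product. The fallback separates enantiomer selection from face selection. It sets out from 3 and comes back at 4. Lipase resolution (CAL-B, vinyl acetate, MTBE) acetylates the (R)-alcohol and leaves the (S)-allylic alcohol F7. F7 is then epoxidised to full conversion in the matched Sharpless system (D-(−)-DIPT, Ti(OiPr)4, t-BuOOH) to give 4.

**Further compounds**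
F1 | step 3 | 3-bromo-4-{(R)-(3,4-dimethoxyphenyl)[(2S)-oxiran-2-yl]methoxy}-5-methoxybenzaldehyde | COc1ccc([C@@H](Oc2c(Br)cc(C=O)cc2OC)[C@@H]3CO3)cc1OC
F2 | step 3 | methyl (E)-3-(3-bromo-4-{(R)-(3,4-dimethoxyphenyl)[(2S)-oxiran-2-yl]methoxy}-5-methoxyphenyl)prop-2-enoate | COc1ccc([C@@H](Oc2c(Br)cc(/C=C/C(=O)OC)cc2OC)[C@@H]3CO3)cc1OC
F3 | step 3 | (E)-3-(3-bromo-4-{(R)-(3,4-dimethoxyphenyl)[(2S)-oxiran-2-yl]methoxy}-5-methoxyphenyl)prop-2-en-1-ol | COc1ccc([C@@H](Oc2c(Br)cc(/C=C/CO)cc2OC)[C@@H]3CO3)cc1OC
F4 | step 5 | (2S,3R)-2-(3,4-dimethoxyphenyl)-3-(hydroxymethyl)-5-iodo-7-methoxy-2,3-dihydro-1-benzofuran-4-ol | COc1ccc([C@H]2Oc3c(OC)cc(I)c(O)c3[C@@H]2CO)cc1OC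
F5 | step 5 | (2S,3R)-2-(3,4-dimethoxyphenyl)-3-(hydroxymethyl)-5-iodo-7-methoxy-2,3-dihydro-1-benzofuran-4-yl trifluoromethanesulfonate | COc1ccc([C@H]2Oc3c(OC)cc(I)c(OS(=O)(=O)C(F)(F)F)c3[C@@H]2CO)cc1OC
F6 | step 5 | (2S,3R)-2-(3,4-dimethoxyphenyl)-3-(hydroxymethyl)-5-[(E)-3-hydroxyprop-1-enyl]-7-methoxy-2,3-dihydro-1-benzofuran-4-yl trifluoromethanesulfonate | COc1ccc([C@H]2Oc3c(OC)cc(/C=C/CO)c(OS(=O)(=O)C(F)(F)F)c3[C@@H]2CO)cc1OC
F7 | step 2 | (S)-1-(3,4-dimethoxyphenyl)prop-2-en-1-ol | COc1ccc([C@@H](O)C=C)cc1OC
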